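**Retrosynthetic overview** (drimane numbering: C1–C10 are the decalin carbons, C11 is the CH2O carbon)

1. Last disconnections: ring A (the C1=C2 bond) by intramolecular aldol condensation of a C1 aldehyde with the C3 methyl ketone, and before it the C11–O–aryl bond by Mitsunobu reaction with isofraxidin.
2. Key disconnection: ring B by an intramolecular Diels-Alder reaction of a dienyl enoate, which forms the C5–C6 and C9–C10 bonds at once, together with a temporary γ-lactone (C1 carbonyl–O–C11).
3. Enabling feature: ring B is a cyclohexene whose C7=C8 double bond lies opposite the C5–C10 ring-fusion bond; C11–O on C9 is cis to C1 on C10, so both fit into one ester tether; C4 on C5 is trans to C1, which corresponds to an (E)-enoate and later gives the trans ring fusion.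
4. Ring order: ring B with the lactone (step 7), lactone opened to a masked aldehyde and the free C11 alcohol (steps 8 and 9), aryl ether (step 10), ring A (step 11). The Diels-Alder step sets only the relative configuration; the absolute configuration comes from a resolution, the separation of diastereomeric SAMP hydrazones in step 9.
5. Fragments: acid 7 from ethyl 2,2-dimethylacetoacetate (steps 1 to 4) and dienol 9 from an enynol (step 5).

Key step: step 7

Remark: 11 and 12 are racemates; their names carry "rac" and their SMILES show the enantiomer that is carried on after step 9.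
Remark: the (E) isomer of 3-methylpent-2-en-4-yn-1-ol (8), isofraxidin (14) and SAMP are taken as commercially available.

Step 1
Reactants: 1 ethyl 2,2-dimethyl-3-oxobutanoate
Product: 2 ethyl 2-methyl-2-(2-methyl-1,3-dioxolan-2-yl)propanoate
Conditions: ethylene glycol (5 equiv), p-TsOH·H2O (cat.), toluene, reflux, Dean-Stark trap
Reagents that add atoms: ethylene glycol, OCCO
Why: Acid-catalysed ketalization with azeotropic removal of water masks the ketone, which would otherwise be reduced in steps 2 and 8; the ester is not affected.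

Step 2
Reactants: 2 ethyl 2-methyl-2-(2-methyl-1,3-dioxolan-2-yl)propanoate
Product: 3 2-methyl-2-(2-methyl-1,3-dioxolan-2-yl)propan-1-ol
Conditions: LiAlH4, THF, 0 °C to rt; Fieser work-up
Reagents that add atoms: none
Why: Hydride reduction of the ester to the primary alcohol; the dioxolane is inert to LiAlH4.

Step 3
Reactants: 3 2-methyl-2-(2-methyl-1,3-dioxolan-2-yl)propan-1-ol; 4 ethyl 2-(triphenylphosphoranylidene)propanoate
Product: 6 ethyl (2E)-2,4-dimethyl-4-(2-methyl-1,3-dioxolan-2-yl)pent-2-enoate, via aldehyde 5 (not isolated)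
Conditions: n-Pr4NRuO4 (cat.), N-methylmorpholine N-oxide, 4 Å molecular sieves, CH2Cl2, rt; filtration through silica and solvent exchange; then 4, toluene, 100 °C
Reagents that add atoms: none
Why: Ley-Griffith oxidation should give the non-enolizable aldehyde 5, and the Wittig reaction of the stabilized α-methyl ylide should then give the trisubstituted enoate with the ester trans to the tertiary alkyl group, as is usual for stabilized ylides.

Step 4
Reactants: 6 ethyl (2E)-2,4-dimethyl-4-(2-methyl-1,3-dioxolan-2-yl)pent-2-enoate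
Product: 7 (2E)-2,4-dimethyl-4-(2-methyl-1,3-dioxolan-2-yl)pent-2-enoic acid
Conditions: LiOH·H2O, THF/MeOH/H2O, 50 °C; then 1 M HCl to pH 4 at 0 °C
Reagents that add atoms: lithium hydroxide, [Li+].[OH-]
Why: Saponification; the quaternary γ-carbon leaves no γ-hydrogen, so the (E) double bond cannot migrate, and the brief cold acidification should spare the dioxolane.

Step 5
Reactants: 8 (2E)-3-methylpent-2-en-4-yn-1-ol
Product: 9 (2E)-3-methylpenta-2,4-dien-1-ol
Conditions: H2 (1 atm), Pd on CaCO3 poisoned with Pb(OAc)2 (Lindlar catalyst), quinoline, EtOAc, rt, stopped after one equivalent of H2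
Reagents that add atoms: none
Why: Lindlar semihydrogenation should reduce the terminal alkyne to the vinyl group and stop there, leaving the (E)-trisubstituted double bond unchanged.

Step 6
Reactants: 7 (2E)-2,4-dimethyl-4-(2-methyl-1,3-dioxolan-2-yl)pent-2-enoic acid; 9 (2E)-3-methylpenta-2,4-dien-1-ol
Product: 10 (2E)-3-methylpenta-2,4-dien-1-yl (2E)-2,4-dimethyl-4-(2-methyl-1,3-dioxolan-2-yl)pent-2-enoate
Conditions: DCC, DMAP (cat.), CH2Cl2, 0 °C to rt
Reagents that add atoms: none
Why: Steglich esterification (carbodiimide activation with acyl transfer by DMAP) is neutral enough for the dioxolane and the diene and does not affect either double-bond geometry.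

Step 7
Reactants: 10 (2E)-3-methylpenta-2,4-dien-1-yl (2E)-2,4-dimethyl-4-(2-methyl-1,3-dioxolan-2-yl)pent-2-enoate
Product: 11 rac-(3aS,7R,7aR)-4,7a-dimethyl-7-[2-(2-methyl-1,3-dioxolan-2-yl)propan-2-yl]-3a,6,7,7a-tetrahydro-2-benzofuran-1(3H)-one
Conditions: toluene (0.01 M), 2,6-di-tert-butyl-4-methylphenol (cat.), sealed tube, 185 °C
Reagents that add atoms: none
Why: A thermal, concerted but asynchronous suprafacial (4+2) cycloaddition should join the unsubstituted diene terminus (C6) to the β-carbon of the enoate (C5) and the tethered diene terminus (C9) to its α-carbon (C10); the closest known reaction type is the type 1 intramolecular Diels-Alder reaction of ester-tethered 1,3,8-nonatrienes (pentadienyl acrylates) to cis-fused hexahydroisobenzofuranones. Ring B closes as the six-membered ring of the (4+2) event and the γ-lactone as the five-membered tether ring of a fused (type 1) cyclization, the three-atom tether fixing the regiochemistry. The C9/C10 relationship (CH2O cis to the carbonyl carbon, hence trans to the angular methyl group) should follow from the tether-endo transition state, the only one that keeps both the α-methyl group and the bulky tertiary alkyl group of the dienophile exo, away from the diene. C5 is controlled by the (E) geometry of the enoate, which is transferred suprafacially and places the tertiary alkyl group trans to the carbonyl carbon, the arrangement that later becomes the trans ring fusion. The step needs tether-endo over tether-exo selectivity and an intact triene at high temperature: the first is secured by the two substituents that seek the exo side, the second by the gem-dimethyl group, which blocks deconjugation of the dienophile, and by high dilution with a radical inhibitor. The achiral triene has no facial bias, so 11 forms as a racemate and the absolute configuration is fixed in step 9.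

Step 8
Reactants: 11 rac-(3aS,7R,7aR)-4,7a-dimethyl-7-[2-(2-methyl-1,3-dioxolan-2-yl)propan-2-yl]-3a,6,7,7a-tetrahydro-2-benzofuran-1(3H)-one
Product: 12 rac-(3aS,7S,7aR)-4,7a-dimethyl-7-[2-(2-methyl-1,3-dioxolan-2-yl)propan-2-yl]-1,3,3a,6,7,7a-hexahydro-2-benzofuran-1-ol (both anomers)
Conditions: i-Bu2AlH, CH2Cl2, -78 °C; aqueous KNaC4H4O6 (potassium sodium tartrate) work-up
Reagents that add atoms: none
Why: Partial reduction of a γ-lactone stops at the lactol because the tetrahedral aluminium alkoxide persists at -78 °C until work-up; the dioxolane and the alkene are inert.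

Step 9
Reactants: 12 rac-(3aS,7S,7aR)-4,7a-dimethyl-7-[2-(2-methyl-1,3-dioxolan-2-yl)propan-2-yl]-1,3,3a,6,7,7a-hexahydro-2-benzofuran-1-ol
Product: 13 [(1S,5S,6R)-6-[(E)-{[(2S)-2-(methoxymethyl)pyrrolidin-1-yl]imino}methyl]-2,6-dimethyl-5-[2-(2-methyl-1,3-dioxolan-2-yl)propan-2-yl]cyclohex-2-en-1-yl]methanol
Conditions: SAMP (1.2 equiv), AcOH (cat.), 4 Å molecular sieves, CH2Cl2, 40 °C; chromatographic separation of the two hydrazone diastereomers
Reagents that add atoms: SAMP, (S)-1-amino-2-(methoxymethyl)pyrrolidine, COC[C@@H]1CCCN1N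
Why: Hydrazone formation on the open hydroxy aldehyde tautomer of the lactol frees the C11 alcohol and masks C1 at the aldehyde level (a free hydroxy enone would later close to a tetrahydrofuran by oxa-Michael addition), and it turns the two enantiomers of 12 into diastereomers, so that their separation, a classical resolution, fixes the absolute configuration; no stereocentre is formed or touched.

Step 10
Reactants: 13 [(1S,5S,6R)-6-[(E)-{[(2S)-2-(methoxymethyl)pyrrolidin-1-yl]imino}methyl]-2,6-dimethyl-5-[2-(2-methyl-1,3-dioxolan-2-yl)propan-2-yl]cyclohex-2-en-1-yl]methanol; 14 isofraxidin (7-hydroxy-6,8-dimethoxy-2H-chromen-2-one)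
Product: 15 6,8-dimethoxy-7-{[(1S,5S,6R)-6-[(E)-{[(2S)-2-(methoxymethyl)pyrrolidin-1-yl]imino}methyl]-2,6-dimethyl-5-[2-(2-methyl-1,3-dioxolan-2-yl)propan-2-yl]cyclohex-2-en-1-yl]methoxy}-2H-chromen-2-one
Conditions: PPh3, DIAD, THF, 0 °C to 40 °C
Reagents that add atoms: none
Why: Mitsunobu etherification: the primary C11 hydroxyl is the only free alcohol, the phenol is acidic enough to protonate the betaine and attacks the oxyphosphonium ion at CH2, so no stereocentre is involved; the hydrazone, the dioxolane and the alkene are inert.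

Step 11
Reactants: 15 6,8-dimethoxy-7-{[(1S,5S,6R)-6-[(E)-{[(2S)-2-(methoxymethyl)pyrrolidin-1-yl]imino}methyl]-2,6-dimethyl-5-[2-(2-methyl-1,3-dioxolan-2-yl)propan-2-yl]cyclohex-2-en-1-yl]methoxy}-2H-chromen-2-one
Product: 18 6,8-dimethoxy-7-{[(1S,4aS,8aR)-2,5,5,8a-tetramethyl-6-oxo-1,4,4a,5,6,8a-hexahydronaphthalen-1-yl]methoxy}-2H-chromen-2-one (CNP0330704.1), via keto aldehyde 16 (not isolated), via aldol 17 (not isolated)
Conditions: 2 M aq. HCl, THF, 40 °C; extraction; then piperidine, AcOH, toluene, 70 °C
Reagents that add atoms: water, O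
Why: Aqueous acid should hydrolyse the hydrazone and the dioxolane to keto aldehyde 16, whose only enolizable position is the methyl group of the ketone, so the piperidinium acetate-mediated intramolecular aldol condensation with the non-enolizable aldehyde can only close the six-membered enone of ring A; C5, C9 and C10 are untouched, the trans ring fusion follows from the trans side arms set in step 7, and the coumarin tolerates this buffer.

**Compound list**

1 | ethyl 2,2-dimethyl-3-oxobutanoate | CCOC(=O)C(C)(C)C(C)=O | starting material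
2 | ethyl 2-methyl-2-(2-methyl-1,3-dioxolan-2-yl)propanoate | CCOC(=O)C(C)(C)C1(C)OCCO1 | intermediate
3 | 2-methyl-2-(2-methyl-1,3-dioxolan-2-yl)propan-1-ol | OCC(C)(C)C1(C)OCCO1 | intermediate
4 | ethyl 2-(triphenylphosphoranylidene)propanoate | CCOC(=O)C(C)=P(c1ccccc1)(c1ccccc1)c1ccccc1 | starting material
5 | 2-methyl-2-(2-methyl-1,3-dioxolan-2-yl)propanal | O=CC(C)(C)C1(C)OCCO1 | intermediate
6 | ethyl (2E)-2,4-dimethyl-4-(2-methyl-1,3-dioxolan-2-yl)pent-2-enoate | CCOC(=O)/C(C)=C/C(C)(C)C1(C)OCCO1 | intermediate
7 | (2E)-2,4-dimethyl-4-(2-methyl-1,3-dioxolan-2-yl)pent-2-enoic acid | OC(=O)/C(C)=C/C(C)(C)C1(C)OCCO1 | intermediate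
8 | (2E)-3-methylpent-2-en-4-yn-1-ol | C#C/C(C)=C/CO | starting material
9 | (2E)-3-methylpenta-2,4-dien-1-ol | C=C/C(C)=C/CO | intermediate
10 | (2E)-3-methylpenta-2,4-dien-1-yl (2E)-2,4-dimethyl-4-(2-methyl-1,3-dioxolan-2-yl)pent-2-enoate | C=C/C(C)=C/COC(=O)/C(C)=C/C(C)(C)C1(C)OCCO1 | intermediate
11 | rac-(3aS,7R,7aR)-4,7a-dimethyl-7-[2-(2-methyl-1,3-dioxolan-2-yl)propan-2-yl]-3a,6,7,7a-tetrahydro-2-benzofuran-1(3H)-one | O=C1OC[C@H]2C(C)=CC[C@H](C(C)(C)C3(C)OCCO3)[C@@]12C | intermediate
12 | rac-(3aS,7S,7aR)-4,7a-dimethyl-7-[2-(2-methyl-1,3-dioxolan-2-yl)propan-2-yl]-1,3,3a,6,7,7a-hexahydro-2-benzofuran-1-ol (both anomers) | OC1OC[C@H]2C(C)=CC[C@H](C(C)(C)C3(C)OCCO3)[C@@]12C | intermediate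
13 | [(1S,5S,6R)-6-[(E)-{[(2S)-2-(methoxymethyl)pyrrolidin-1-yl]imino}methyl]-2,6-dimethyl-5-[2-(2-methyl-1,3-dioxolan-2-yl)propan-2-yl]cyclohex-2-en-1-yl]methanol | OC[C@H]1C(C)=CC[C@H](C(C)(C)C2(C)OCCO2)[C@@]1(C)/C=N/N1CCC[C@H]1COC | intermediate
14 | isofraxidin (7-hydroxy-6,8-dimethoxy-2H-chromen-2-one) | COc1cc2ccc(=O)oc2c(OC)c1O | starting material
15 | 6,8-dimethoxy-7-{[(1S,5S,6R)-6-[(E)-{[(2S)-2-(methoxymethyl)pyrrolidin-1-yl]imino}methyl]-2,6-dimethyl-5-[2-(2-methyl-1,3-dioxolan-2-yl)propan-2-yl]cyclohex-2-en-1-yl]methoxy}-2H-chromen-2-one | COc1cc2ccc(=O)oc2c(OC)c1OC[C@H]1C(C)=CC[C@H](C(C)(C)C2(C)OCCO2)[C@@]1(C)/C=N/N1CCC[C@H]1COC | intermediate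
16 | (1R,2S,6S)-2-{[(6,8-dimethoxy-2-oxo-2H-chromen-7-yl)oxy]methyl}-1,3-dimethyl-6-(2-methyl-3-oxobutan-2-yl)cyclohex-3-ene-1-carbaldehyde | COc1cc2ccc(=O)oc2c(OC)c1OC[C@H]1C(C)=CC[C@H](C(C)(C)C(C)=O)[C@@]1(C)C=O | intermediate
17 | (4aR,5S,8aS)-5-{[(6,8-dimethoxy-2-oxo-2H-chromen-7-yl)oxy]methyl}-4-hydroxy-1,1,4a,6-tetramethyl-3,4,4a,5,8,8a-hexahydronaphthalen-2(1H)-one (either carbinol epimer) | COc1cc2ccc(=O)oc2c(OC)c1OC[C@H]1C(C)=CC[C@@H]2C(C)(C)C(=O)CC(O)[C@]21C | intermediate
18 | 6,8-dimethoxy-7-{[(1S,4aS,8aR)-2,5,5,8a-tetramethyl-6-oxo-1,4,4a,5,6,8a-hexahydronaphthalen-1-yl]methoxy}-2H-chromen-2-one (CNP0330704.1) | COc1cc2ccc(=O)oc2c(OC)c1OC[C@H]1C(C)=CC[C@@H]2C(C)(C)C(=O)C=C[C@]21C | target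

**Step count and risks**

Total steps: 11. Longest linear sequence: 10 (steps 1 to 4 and 6 to 11).

Step 7 (most likely to fail). The cycloaddition may be too slow: the ester has to leave its preferred rotamer to reach the reactive geometry, and the dienophile is trisubstituted with a neopentyl-type β-carbon, so thermal polymerization of the diene may outrun ring closure. The fallback changes the tether; it sets out from acid 7 and dienol 9 and comes back at lactone 11. Acid 7 would be coupled with N-methylhydroxylamine (carbodiimide activation) to give the N-methylhydroxamic acid F1, which would be O-alkylated with dienol 9 under Mitsunobu conditions to the O-dienyl hydroxamate F2. The two amide rotamers of a hydroxamate are close in energy, so the tether reaches the reactive geometry more easily than an ester, and the cycloaddition should proceed near 110 °C through the same tether-endo transition state to the cis-fused benzoxazinone F3. N–O cleavage with SmI2 would give the hydroxy N-methylamide F4, and acid-catalysed N-to-O acyl transfer (camphorsulfonic acid, toluene, 80 °C) would expel the amine and return 11.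

Step 10. The activated alcohol may undergo β-elimination toward the conjugated exocyclic diene, or the phenoxide, flanked by two methoxy groups, may fail to attack the hindered oxyphosphonium ion. The fallback replaces the redox condensation by a two-stage Williamson ether synthesis; it sets out from 13 and comes back at 15. Alcohol 13 would be converted into its methanesulfonate F5 (MsCl, Et3N, CH2Cl2, 0 °C), which would be displaced by the caesium phenoxide of isofraxidin 14 (Cs2CO3, DMF, 60 °C) to give 15.

Step 9. The two hydrazone diastereomers may co-elute, so that the resolution fails. The fallback resolves one stage earlier through crystalline amides; it sets out from 11 and comes back at 11, then as a single enantiomer. Racemic 11 would be opened with the dimethylaluminium amide of (S)-1-phenylethylamine (from AlMe3, toluene, 60 °C) to give the hydroxy amide F6 and its diastereomer F7, which should be separable by crystallization or chromatography. F6 would be relactonized (camphorsulfonic acid, toluene, 80 °C, with loss of the amine) to the (3aS,7R,7aR) enantiomer of 11, and steps 8 and 9 would then give 13 as the only hydrazone.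

Further compounds
F1 | step 7 | (2E)-N-hydroxy-N,2,4-trimethyl-4-(2-methyl-1,3-dioxolan-2-yl)pent-2-enamide | CN(O)C(=O)/C(C)=C/C(C)(C)C1(C)OCCO1
F2 | step 7 | (2E)-N,2,4-trimethyl-N-{[(2E)-3-methylpenta-2,4-dien-1-yl]oxy}-4-(2-methyl-1,3-dioxolan-2-yl)pent-2-enamide | C=C/C(C)=C/CON(C)C(=O)/C(C)=C/C(C)(C)C1(C)OCCO1
F3 | step 7 | rac-(4aR,5R,8aS)-3,4a,8-trimethyl-5-[2-(2-methyl-1,3-dioxolan-2-yl)propan-2-yl]-4a,5,6,8a-tetrahydro-1H-2,3-benzoxazin-4(3H)-one | CN1OC[C@H]2C(C)=CC[C@H](C(C)(C)C3(C)OCCO3)[C@@]2(C)C1=O
F4 | step 7 | rac-(1R,2S,6R)-2-(hydroxymethyl)-N,1,3-trimethyl-6-[2-(2-methyl-1,3-dioxolan-2-yl)propan-2-yl]cyclohex-3-ene-1-carboxamide | OC[C@H]1C(C)=CC[C@H](C(C)(C)C2(C)OCCO2)[C@@]1(C)C(=O)NC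
F5 | step 10 | [(1S,5S,6R)-6-[(E)-{[(2S)-2-(methoxymethyl)pyrrolidin-1-yl]imino}methyl]-2,6-dimethyl-5-[2-(2-methyl-1,3-dioxolan-2-yl)propan-2-yl]cyclohex-2-en-1-yl]methyl methanesulfonate | CS(=O)(=O)OC[C@H]1C(C)=CC[C@H](C(C)(C)C2(C)OCCO2)[C@@]1(C)/C=N/N1CCC[C@H]1COC
F6 | step 9 | (1R,2S,6R)-2-(hydroxymethyl)-1,3-dimethyl-6-[2-(2-methyl-1,3-dioxolan-2-yl)propan-2-yl]-N-[(1S)-1-phenylethyl]cyclohex-3-ene-1-carboxamide | OC[C@H]1C(C)=CC[C@H](C(C)(C)C2(C)OCCO2)[C@@]1(C)C(=O)N[C@@H](C)c1ccccc1
F7 | step 9 | (1S,2R,6S)-2-(hydroxymethyl)-1,3-dimethyl-6-[2-(2-methyl-1,3-dioxolan-2-yl)propan-2-yl]-N-[(1S)-1-phenylethyl]cyclohex-3-ene-1-carboxamide | OC[C@@H]1C(C)=CC[C@@H](C(C)(C)C2(C)OCCO2)[C@]1(C)C(=O)N[C@@H](C)c1ccccc1
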